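If a reaction speeds itself up on what it releases, I ask first how much must be released before the speeding counts, and I put that question to two flasks, spring and midnight, which differ in protic impurity.

in all of them: starting material 25 mM; coupling partner 125 mM; base 7.50 mM; time 20 h
- spring: protic impurity 12.0 mM
- midnight: protic impurity 16.0 mM

    base + released group ⇌ salt, settled at all times (K1 = 1.0 × 10⁶ M⁻¹)
    starting material + coupling partner → product + released group (k2 = 0.0076 M⁻¹ h⁻¹)
    starting material + protic impurity → quenched substrate (k3 = 120 M⁻¹ h⁻¹)
    starting material + coupling partner + released group → product + 2 released group (k4 = 590 M⁻² h⁻¹)

- which of these there is most of at the end, counted by the starting material in it, spring (product / starting material)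
- which of these there is most of at the end, counted by the starting material in it, midnight (product / starting material)
- how much there is at the end of the one of these that leads, in percent of the starting material charged: spring
- how much there is at the end of the one of these that leads, in percent of the starting material charged: midnight

I followed the rate of the plain coupling, in which starting material meets coupling partner unaided. In spring it began at

R = 0.0076 M⁻¹ h⁻¹ × 25 mM × 125 mM = 0.0238 mM h⁻¹.

In spring, with the other concentrations held at their charge, the protic impurity takes starting material with a half-life of 0.48 h, shorter than the 30 d of the plain coupling, which is pseudo-first-order in starting material, so I let it destroy its own charge one for one at the outset, and I reckoned midnight the same way. That cut the rate by a factor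

S = (25 mM − 12.0 mM) / 25 mM = 0.520 in spring, and 0.360 at midnight.

The plain coupling's own drain over 20 h slowed it by a further factor of 0.981, which I left out of the release. I then expected R × S × t, that is 0.247 mM released in spring and 0.171 mM at midnight, with starting material leading at 51.0% in spring and 35.3% at midnight.

The speeding depends on free released group, which the base holds as salt. The assisted coupling equals the plain one when salt stands to free base as

G = 1.0 × 10⁶ M⁻¹ × 0.0076 M⁻¹ h⁻¹ / 590 M⁻² h⁻¹ = 12.9,

N = 7.50 mM × G / (1 + G) = 6.96 mM.

This N is the crossing release, the amount released at which control passes to the assisted coupling. The free released group at the crossing, 0.0129 mM, is small beside N, so I left it out of this balance. Since 0.247 mM in spring and 0.171 mM at midnight are each far less than N, I expected the plain coupling to keep control in both flasks.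

The forecast put starting material ahead at 51% in spring and 35.3% at midnight, stating that “no takeoff occurs”, and the simulation gave starting material ahead at 51.0% in spring and 35.3% at midnight, with product at 0.999% in spring and 0.709% at midnight.

In spring the salt at the end stood at 0.250 mM, which is 3.59% of N. A neighbour of midnight charged with 3.0 mM of base has its crossing release lowered to 2.78 mM, while the reckoned release stays 0.171 mM, still far below it. That flask ended with 0.178 mM of salt and 35.3% of its starting material.

(Its constants were drawn at random within sensible limits; no experiment stands behind them.)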